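**Retrosynthetic overview**
1. Ester C–O bond: target 15 ⇒ syn β-hydroxy ketone 13 + 3,4-dimethoxybenzoyl chloride 14 (last step).
2. Methyl ketone: 13 ⇒ O-triethylsilyl Weinreb amide 10 + MeMgBr.
3. Key C–C bond (C3–C4 of the butanone chain): intermolecular Evans syn aldol of propionimide 4 (from auxiliary 1 + propanoyl chloride 2) with 3,4-dimethoxybenzaldehyde 5. This sets both stereocentres.
4. Rings: none is formed. Both arenes are bought intact (5 and 14), and the oxazolidinone ring of 1 is a recoverable auxiliary.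

Assumption: (R)-4-benzyl-1,3-oxazolidin-2-one (from D-phenylalaninol) counts as a cheap commercial starting material; it is recovered in step 3.

Stereochemical check of the target: both centres are R (C1 and C2 of the 3-oxobutyl chain). This is the syn aldol relationship, enantiomeric to the product of the (S)-benzyl auxiliary, hence the (R)-auxiliary.

**Route**

Step 1
Reactants: 1 (4R)-4-benzyl-1,3-oxazolidin-2-one; 2 propanoyl chloride
Product: 4 (4R)-4-benzyl-3-propanoyl-1,3-oxazolidin-2-one, via N-lithio oxazolidinone 3 (not isolated)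
Conditions: n-BuLi (1.05 equiv), THF, –78 °C; then 2, –78 → 0 °C
Reagents that add atoms: none
Why: N-acylation (nucleophilic acyl substitution) of the lithiated carbamate nitrogen by the acid chloride is fast and clean at low temperature and does not touch the existing stereocentre.

Step 2
Reactants: 4 (4R)-4-benzyl-3-propanoyl-1,3-oxazolidin-2-one; 5 3,4-dimethoxybenzaldehyde
Product: 8 (4R)-4-benzyl-3-[(2R,3R)-3-(3,4-dimethoxyphenyl)-3-hydroxy-2-methylpropanoyl]-1,3-oxazolidin-2-one, via (Z)-dibutylboron enolate 6 (not isolated), via dibutylboron aldolate 7 (not isolated)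
Conditions: Bu2BOTf (1.2 equiv), i-Pr2NEt (1.4 equiv), CH2Cl2, 0 °C; then 5, –78 → 0 °C; pH 7 buffer (KH2PO4/K2HPO4), MeOH, 30% H2O2, 0 °C
Reagents that add atoms: none
Why: Evans syn aldol addition, in which the (Z)-boron enolate reacts through a closed chair (Zimmerman–Traxler) transition state on the enolate face away from the benzyl group of the dipole-opposed auxiliary, setting both new centres as 2R,3R (syn).

Step 3
Reactants: 8 (4R)-4-benzyl-3-[(2R,3R)-3-(3,4-dimethoxyphenyl)-3-hydroxy-2-methylpropanoyl]-1,3-oxazolidin-2-one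
Product: 9 (2R,3R)-3-(3,4-dimethoxyphenyl)-3-hydroxy-N-methoxy-N,2-dimethylpropanamide
Conditions: MeNHOMe·HCl (3 equiv), AlMe3 (3 equiv), CH2Cl2, –20 → 0 °C; cold 0.5 M aq. HCl quench
Reagents that add atoms: N,O-dimethylhydroxylamine hydrochloride, CNOC.Cl
Why: Weinreb transamination, in which the aluminium amide, directed by the free β-alkoxide, attacks only the exocyclic imide carbonyl and releases the auxiliary without disturbing either stereocentre.

Step 4
Reactants: 9 (2R,3R)-3-(3,4-dimethoxyphenyl)-3-hydroxy-N-methoxy-N,2-dimethylpropanamide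
Product: 10 (2R,3R)-3-(3,4-dimethoxyphenyl)-N-methoxy-N,2-dimethyl-3-(triethylsilyloxy)propanamide
Conditions: TESCl (1.3 equiv), imidazole (2.5 equiv), DMF, 0 °C → rt
Reagents that add atoms: chlorotriethylsilane (TESCl), CC[Si](Cl)(CC)CC
Why: Silyl ether formation (O-silylation) masks the benzylic hydroxyl so that no metal aldolate, and hence no retro-aldol or syn/anti scrambling, can arise in the organomagnesium step.

Step 5
Reactants: 10 (2R,3R)-3-(3,4-dimethoxyphenyl)-N-methoxy-N,2-dimethyl-3-(triethylsilyloxy)propanamide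
Product: 12 (3R,4R)-4-(3,4-dimethoxyphenyl)-3-methyl-4-(triethylsilyloxy)butan-2-one, via bromomagnesium hemiaminal chelate 11 (not isolated)
Conditions: MeMgBr (2.5 equiv), THF, 0 °C; sat. aq. NH4Cl
Reagents that add atoms: methylmagnesium bromide, C[Mg]Br
Why: Weinreb ketone synthesis, in which the N-methoxy chelate holds the tetrahedral adduct until quench, so exactly one methyl is delivered and the α-stereocentre is never enolised.

Step 6
Reactants: 12 (3R,4R)-4-(3,4-dimethoxyphenyl)-3-methyl-4-(triethylsilyloxy)butan-2-one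
Product: 13 (3R,4R)-4-(3,4-dimethoxyphenyl)-4-hydroxy-3-methylbutan-2-one
Conditions: HF·pyridine, pyridine, THF, 0 °C → rt; aq. NaHCO3
Reagents that add atoms: none
Why: Buffered fluoride desilylation cleaves only the Si–O bond under mildly acidic conditions, avoiding the base-triggered retro-aldol and β-elimination pathways of a β-oxy ketone and leaving both centres intact.

Step 7
Reactants: 13 (3R,4R)-4-(3,4-dimethoxyphenyl)-4-hydroxy-3-methylbutan-2-one; 14 3,4-dimethoxybenzoyl chloride
Product: 15 (1R,2R)-1-(3,4-dimethoxyphenyl)-2-methyl-3-oxobutyl 3,4-dimethoxybenzoate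
Conditions: 14 (1.5 equiv), pyridine (3 equiv), DMAP (0.1 equiv), CH2Cl2, 0 °C → rt
Reagents that add atoms: none
Why: DMAP-catalysed O-acylation (nucleophilic acyl substitution via the N-acylpyridinium) forms the ester at oxygen with retention at the carbinol carbon, the weak base and low temperature keeping C3 epimerisation and E1cB loss of the new benzoate at bay.

**Compound list**
1 | (4R)-4-benzyl-1,3-oxazolidin-2-one | O=C1N[C@H](Cc2ccccc2)CO1 | starting material
2 | propanoyl chloride | CCC(Cl)=O | starting material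
3 | N-lithio-(4R)-4-benzyl-1,3-oxazolidin-2-one | [Li]N1[C@H](Cc2ccccc2)COC1=O | intermediate
4 | (4R)-4-benzyl-3-propanoyl-1,3-oxazolidin-2-one | CCC(=O)N1[C@H](Cc2ccccc2)COC1=O | intermediate
5 | 3,4-dimethoxybenzaldehyde (veratraldehyde) | COc1ccc(C=O)cc1OC | starting material
6 | (Z)-dibutylboron enolate of 4, (4R)-4-benzyl-3-[(1Z)-1-(dibutylboranyloxy)prop-1-en-1-yl]-1,3-oxazolidin-2-one | CCCCB(CCCC)O/C(=C\C)N1[C@H](Cc2ccccc2)COC1=O | intermediate
7 | dibutylboron aldolate (O-dibutylboranyl derivative of 8 at the carbinol oxygen, 2R,3R) | CCCCB(CCCC)O[C@@H](c1ccc(OC)c(OC)c1)[C@@H](C)C(=O)N1[C@H](Cc2ccccc2)COC1=O | intermediate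
8 | (4R)-4-benzyl-3-[(2R,3R)-3-(3,4-dimethoxyphenyl)-3-hydroxy-2-methylpropanoyl]-1,3-oxazolidin-2-one | O[C@@H](c1ccc(OC)c(OC)c1)[C@@H](C)C(=O)N1[C@H](Cc2ccccc2)COC1=O | intermediate
9 | (2R,3R)-3-(3,4-dimethoxyphenyl)-3-hydroxy-N-methoxy-N,2-dimethylpropanamide | O[C@@H](c1ccc(OC)c(OC)c1)[C@@H](C)C(=O)N(C)OC | intermediate
10 | (2R,3R)-3-(3,4-dimethoxyphenyl)-N-methoxy-N,2-dimethyl-3-(triethylsilyloxy)propanamide | CC[Si](CC)(CC)O[C@@H](c1ccc(OC)c(OC)c1)[C@@H](C)C(=O)N(C)OC | intermediate
11 | bromomagnesium hemiaminal chelate (tetrahedral adduct of MeMgBr to the amide carbonyl of 10; new hemiaminal carbon undefined) | CC[Si](CC)(CC)O[C@@H](c1ccc(OC)c(OC)c1)[C@@H](C)C(C)(O[Mg]Br)N(C)OC | intermediate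
12 | (3R,4R)-4-(3,4-dimethoxyphenyl)-3-methyl-4-(triethylsilyloxy)butan-2-one | CC[Si](CC)(CC)O[C@@H](c1ccc(OC)c(OC)c1)[C@@H](C)C(C)=O | intermediate
13 | (3R,4R)-4-(3,4-dimethoxyphenyl)-4-hydroxy-3-methylbutan-2-one | O[C@@H](c1ccc(OC)c(OC)c1)[C@@H](C)C(C)=O | intermediate
14 | 3,4-dimethoxybenzoyl chloride (veratroyl chloride) | COc1ccc(C(Cl)=O)cc1OC | starting material
15 | (1R,2R)-1-(3,4-dimethoxyphenyl)-2-methyl-3-oxobutyl 3,4-dimethoxybenzoate (CNP0269359.2) | COc1ccc(C(=O)O[C@@H](c2ccc(OC)c(OC)c2)[C@@H](C)C(C)=O)cc1OC | target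

**Step count**
Total steps: 7. Longest linear sequence: 7 (1 → 4 → 8 → 9 → 10 → 12 → 13 → 15).

**Three steps most likely to fail, with fallbacks**

Step 2 (aldol). The electron-rich aldehyde 5 is a sluggish electrophile and its aldolate is prone to reversal, so conversion or diastereoselectivity may fall short. The fallback sets out from 5 (with 2) and comes back at 9. Commercial (4R)-4-benzyl-1,3-thiazolidine-2-thione is acylated with 2 (Et3N, DMAP cat., CH2Cl2) to give (4R)-4-benzyl-3-propanoyl-1,3-thiazolidine-2-thione F1. Soft enolisation with TiCl4 (1.05 equiv), i-Pr2NEt (1.1 equiv) and N-methyl-2-pyrrolidinone (1 equiv) in CH2Cl2 at 0 °C gives the trichlorotitanium (Z)-enolate F2. This adds to 5 at –78 → 0 °C through the non-chelated chair transition state, with the same facial sense as the boron aldol, to give the trichlorotitanium aldolate F3. Aqueous NH4Cl then liberates (4R)-4-benzyl-3-[(2R,3R)-3-(3,4-dimethoxyphenyl)-3-hydroxy-2-methylpropanoyl]-1,3-thiazolidine-2-thione F4. The thione auxiliary is displaced directly by MeNHOMe·HCl/imidazole in CH2Cl2 at rt to give 9, which also removes the need for AlMe3 in step 3.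

Step 6 (desilylation). The electron-rich benzylic C–O bond may ionise under HF, epimerising C4, or the freed β-hydroxy ketone may eliminate or retro-aldolise on work-up. The fallback sets out from 9 and comes back at 13, omitting the silyl group altogether. Unprotected 9 is treated with MeMgBr (3.5 equiv) in THF at –20 → 0 °C. The first equivalent forms the magnesium alkoxide and the second adds to the amide, giving the bis(bromomagnesium) tetrahedral adduct F5, which is held as a chelate in the cold and collapses to 13 on aqueous NH4Cl quench. This bypasses steps 4–6 at the price of a transient metal aldolate.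

Step 7 (esterification). The hindered benzylic alcohol may acylate slowly, and the product is a β-aroyloxy ketone that can undergo E1cB elimination to the aryl enone or epimerise at C3 under amine base. The fallback sets out from 9 and comes back at 15, installing the ester before the ketone exists. Amide 9, whose α-hydrogen is far less acidic than that of a ketone, is acylated with 14 (pyridine, DMAP, CH2Cl2) to give (1R,2R)-1-(3,4-dimethoxyphenyl)-3-[methoxy(methyl)amino]-2-methyl-3-oxopropyl 3,4-dimethoxybenzoate F6. MeMgBr (1.2 equiv, THF, –78 → –40 °C) then adds to the chelating Weinreb amide in preference to the deactivated, hindered electron-rich benzoate, giving the bromomagnesium hemiaminal chelate F7. Aqueous NH4Cl releases 15, so the β-acyloxy ketone never meets an amine base. The known risk of this fallback is competing attack of MeMgBr on the ester.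

**Further compounds**
F1 | step 2 | (4R)-4-benzyl-3-propanoyl-1,3-thiazolidine-2-thione | CCC(=O)N1[C@H](Cc2ccccc2)CSC1=S
F2 | step 2 | trichlorotitanium (Z)-enolate of F1 | C/C=C(\O[Ti](Cl)(Cl)Cl)N1[C@H](Cc2ccccc2)CSC1=S
F3 | step 2 | trichlorotitanium aldolate (O-titanated F4, 2R,3R) | Cl[Ti](Cl)(Cl)O[C@@H](c1ccc(OC)c(OC)c1)[C@@H](C)C(=O)N1[C@H](Cc2ccccc2)CSC1=S
F4 | step 2 | (4R)-4-benzyl-3-[(2R,3R)-3-(3,4-dimethoxyphenyl)-3-hydroxy-2-methylpropanoyl]-1,3-thiazolidine-2-thione | O[C@@H](c1ccc(OC)c(OC)c1)[C@@H](C)C(=O)N1[C@H](Cc2ccccc2)CSC1=S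
F5 | step 6 | bis(bromomagnesium) tetrahedral adduct of MeMgBr to 9 (alkoxide and hemiaminal both magnesiated) | Br[Mg]O[C@@H](c1ccc(OC)c(OC)c1)[C@@H](C)C(C)(O[Mg]Br)N(C)OC
F6 | step 7 | (1R,2R)-1-(3,4-dimethoxyphenyl)-3-[methoxy(methyl)amino]-2-methyl-3-oxopropyl 3,4-dimethoxybenzoate | COc1ccc(C(=O)O[C@@H](c2ccc(OC)c(OC)c2)[C@@H](C)C(=O)N(C)OC)cc1OC
F7 | step 7 | bromomagnesium hemiaminal chelate from MeMgBr and F6 | COc1ccc(C(=O)O[C@@H](c2ccc(OC)c(OC)c2)[C@@H](C)C(C)(O[Mg]Br)N(C)OC)cc1OC
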